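**Retrosynthetic overview**
- The last C–C bond is C5–CH2 of the side chain: Negishi coupling of a C5 iodide with the (S)-alkylzinc cut out of (R)-limonene oxide (ring C1=C2 cleaved, the old C2 excised).
- Before that, the C7 aroyl group comes from lithiation between O1 and the 6-OMe and a Weinreb amide; O4 goes from silyl to methyl; the 6-OMe is cleaved by chelation to the new ketone.
- The strategy rests on the dihydrofuran ring O1–C2–C3–C3a–C7a: C3 is a benzylic CH2 and C2 is the α-carbon of an aryl alkyl ether. The C2–C3 bond is therefore made from a benzylic cobalt carbene radical and the OCH2 group of a 2-alkoxybenzaldehyde tosylhydrazone, which closes the only ring built in the route (both benzene rings are bought) and sets C2.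
- The hydrazone comes in five steps from 2,4,6-trihydroxybenzaldehyde, isobutylene oxide and tosyl hydrazide.

Key step: step 6

Assumption: the sense of induction of the chiral Co(II) porphyrin is not predicted here; both ligand antipodes exist, and the one that gives (S) at C2 is meant throughout.

**Route**

Step 1
Reactants: 1 2,4,6-trihydroxybenzaldehyde
Product: 2 2,6-dihydroxy-4-methoxybenzaldehyde
Conditions: MeI (1.0 equiv), Li2CO3 (1.1 equiv), DMF, 40 °C
Reagents that add atoms: iodomethane CI
Why: Williamson O-methylation under weak-base control should take the 4-OH, which is para to the formyl group, the most acidic phenol and the only one not held in the hydrogen bond to C=O.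

Step 2
Reactants: 2 2,6-dihydroxy-4-methoxybenzaldehyde; 3 isobutylene oxide (2,2-dimethyloxirane)
Product: 4 2-hydroxy-6-(2-hydroxy-2-methylpropoxy)-4-methoxybenzaldehyde
Conditions: 3 (2 equiv), K2CO3 (0.2 equiv), DMF, 80 °C, sealed tube
Reagents that add atoms: none
Why: Base-catalysed SN2 opening of the epoxide by the phenoxide at the unhindered CH2 gives the aryl ether with the tertiary alcohol, and the second ortho-OH stays chelated to the aldehyde so that mono-alkylation should prevail.

Step 3
Reactants: 4 2-hydroxy-6-(2-hydroxy-2-methylpropoxy)-4-methoxybenzaldehyde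
Product: 5 2-(tert-butyldimethylsilyloxy)-6-(2-hydroxy-2-methylpropoxy)-4-methoxybenzaldehyde
Conditions: TBSCl (1.2 equiv), imidazole (2.5 equiv), DMF, 0 °C → rt
Reagents that add atoms: tert-butyldimethylsilyl chloride CC(C)(C)[Si](C)(C)Cl
Why: Silyl chloride/imidazole silylation is selective for the phenol, since a tertiary alcohol does not react with TBSCl under these conditions.

Step 4
Reactants: 5 2-(tert-butyldimethylsilyloxy)-6-(2-hydroxy-2-methylpropoxy)-4-methoxybenzaldehyde
Product: 6 2-(tert-butyldimethylsilyloxy)-4-methoxy-6-[2-methyl-2-(triethylsilyloxy)propoxy]benzaldehyde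
Conditions: TESOTf (1.3 equiv), 2,6-lutidine (2 equiv), CH2Cl2, −78 → 0 °C
Reagents that add atoms: triethylsilyl triflate CC[Si](CC)(CC)OS(=O)(=O)C(F)(F)F
Why: A silyl triflate with a hindered pyridine base is the standard way to silylate a tertiary alcohol and leaves the aldehyde and the aryl silyl ether alone.

Step 5
Reactants: 6 2-(tert-butyldimethylsilyloxy)-4-methoxy-6-[2-methyl-2-(triethylsilyloxy)propoxy]benzaldehyde; 7 p-toluenesulfonyl hydrazide
Product: 8 (E)-N'-{2-(tert-butyldimethylsilyloxy)-4-methoxy-6-[2-methyl-2-(triethylsilyloxy)propoxy]benzylidene}-4-methylbenzenesulfonohydrazide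
Conditions: 7 (1.05 equiv), THF, MgSO4, rt
Reagents that add atoms: none
Why: Condensation of an aromatic aldehyde with a sulfonyl hydrazide gives the (E)-hydrazone, and the aprotic medium spares the aryl silyl ether.

Step 6
Reactants: 8 (E)-N'-{2-(tert-butyldimethylsilyloxy)-4-methoxy-6-[2-methyl-2-(triethylsilyloxy)propoxy]benzylidene}-4-methylbenzenesulfonohydrazide
Product: 10 (S)-4-(tert-butyldimethylsilyloxy)-6-methoxy-2-[2-(triethylsilyloxy)propan-2-yl]-2,3-dihydrobenzofuran, via aryldiazomethane 9 (not isolated)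
Conditions: Cs2CO3 (2 equiv), Co(II) complex of a D2-symmetric chiral amidoporphyrin (ChenPhyrin type, antipode giving S; 3 mol %), toluene, 60 °C, N2
Reagents that add atoms: none
Why: Caesium carbonate converts 8 into the aryldiazomethane 9 (Bamford–Stevens), which the Co(II) metalloradical traps with loss of N2 as an α-Co(III)-benzyl (carbene) radical; this radical takes a hydrogen atom from the ether OCH2 group through a six-membered transition state (1,5-HAT), and the resulting α-aryloxy radical displaces Co(II) at the benzylic carbon, forming C2–C3. The closest known reaction is the Co(II)–porphyrin metalloradical 1,5-C–H alkylation of aryldiazomethanes made in situ from sulfonylhydrazones; a non-benzylic OCH2 flanked by a quaternary carbon has not been examined and is the open point of the route. The dihydrofuran ring (O1–C2–C3–C3a–C7a) is closed in the 5-exo-tet mode by intramolecular radical substitution at the Co–C bond. C2 is created in this C–C bond-forming event, where the planar α-oxy radical sits in the chiral pocket of the amidoporphyrin (amide N–H hydrogen bonds and the chiral amide walls), so the ligand antipode fixes (S). The step needs site selectivity for the OCH2 hydrogens and chemoselectivity over carbene dimerisation: that CH2 is the only activated C–H within 1,5-reach, the second ortho oxygen carries TBS (no O–CH3 hydrogens, and Si–CH3 is one atom further and unactivated), the 4-OMe is out of reach, the substrate has no alkene to cyclopropanate, and the aprotic medium keeps the silyl ethers intact.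

Step 7
Reactants: 11 methyl 3-hydroxybenzoate
Product: 12 methyl 3-(triisopropylsilyloxy)benzoate
Conditions: TIPSCl (1.1 equiv), imidazole (2.2 equiv), DMF, rt
Reagents that add atoms: triisopropylsilyl chloride CC(C)[Si](Cl)(C(C)C)C(C)C
Why: Standard phenol silylation; TIPS is chosen because it must later survive organolithium, carbonate/methanol and BCl3 and leave with fluoride at the end.

Step 8
Reactants: 12 methyl 3-(triisopropylsilyloxy)benzoate
Product: 13 N-methoxy-N-methyl-3-(triisopropylsilyloxy)benzamide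
Conditions: MeNHOMe·HCl (1.5 equiv), i-PrMgCl (3.0 equiv), THF, −20 → 0 °C
Reagents that add atoms: N,O-dimethylhydroxylamine hydrochloride CNOC.Cl
Why: The magnesium amide of N,O-dimethylhydroxylamine converts the ester directly into the Weinreb amide, and the stable tetrahedral chelate prevents further addition.

Step 9
Reactants: 10 (S)-4-(tert-butyldimethylsilyloxy)-6-methoxy-2-[2-(triethylsilyloxy)propan-2-yl]-2,3-dihydrobenzofuran; 13 N-methoxy-N-methyl-3-(triisopropylsilyloxy)benzamide
Product: 15 (S)-{4-(tert-butyldimethylsilyloxy)-6-methoxy-2-[2-(triethylsilyloxy)propan-2-yl]-2,3-dihydrobenzofuran-7-yl}[3-(triisopropylsilyloxy)phenyl]methanone, via aryllithium 14 (not isolated)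
Conditions: n-BuLi (1.2 equiv), TMEDA (1.2 equiv), THF, −20 → 0 °C; then 13 (1.3 equiv), −78 °C → rt; aq. NH4Cl
Reagents that add atoms: none
Why: Directed ortho-metalation should occur at C7, which lies between two lithium-coordinating oxygens (O1 and the 6-OMe), whereas C5 is shielded by the bulky, non-coordinating OTBS group, and acylation of the aryllithium with the Weinreb amide stops at the ketone.

Step 10
Reactants: 15 (S)-{4-(tert-butyldimethylsilyloxy)-6-methoxy-2-[2-(triethylsilyloxy)propan-2-yl]-2,3-dihydrobenzofuran-7-yl}[3-(triisopropylsilyloxy)phenyl]methanone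
Product: 17 (S)-{4,6-dimethoxy-2-[2-(triethylsilyloxy)propan-2-yl]-2,3-dihydrobenzofuran-7-yl}[3-(triisopropylsilyloxy)phenyl]methanone, via phenol 16 (not isolated)
Conditions: K2CO3 (1.5 equiv), MeOH/THF, 0 °C → rt; evaporate; MeI (3 equiv), K2CO3 (2 equiv), DMF, rt
Reagents that add atoms: iodomethane CI
Why: The 4-O–TBS bond is para to the new ketone (a vinylogous silyl ester) and should be methanolysed much faster than the bulkier meta-placed aryl OTIPS or the tertiary alkyl OTES, and the liberated phenoxide is then O-methylated (Williamson).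

Step 11
Reactants: 17 (S)-{4,6-dimethoxy-2-[2-(triethylsilyloxy)propan-2-yl]-2,3-dihydrobenzofuran-7-yl}[3-(triisopropylsilyloxy)phenyl]methanone
Product: 18 (S)-{6-hydroxy-4-methoxy-2-[2-(triethylsilyloxy)propan-2-yl]-2,3-dihydrobenzofuran-7-yl}[3-(triisopropylsilyloxy)phenyl]methanone
Conditions: BCl3 (1.2 equiv), CH2Cl2, −78 → −40 °C; aq. NaHCO3
Reagents that add atoms: none
Why: Chelation-controlled aryl methyl ether cleavage: boron binds the ketone oxygen and the ortho 6-OMe in a six-membered chelate so that chloride removes only that methyl, while the 4-OMe (para), the secondary O1–C2 bond and the hindered silyl ethers should not be engaged by near-stoichiometric reagent at low temperature.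

Step 12
Reactants: 18 (S)-{6-hydroxy-4-methoxy-2-[2-(triethylsilyloxy)propan-2-yl]-2,3-dihydrobenzofuran-7-yl}[3-(triisopropylsilyloxy)phenyl]methanone
Product: 19 (S)-{6-hydroxy-5-iodo-4-methoxy-2-[2-(triethylsilyloxy)propan-2-yl]-2,3-dihydrobenzofuran-7-yl}[3-(triisopropylsilyloxy)phenyl]methanone
Conditions: NIS (1.05 equiv), CH2Cl2, 0 °C, dark
Reagents that add atoms: N-iodosuccinimide O=C1CCC(=O)N1I
Why: Electrophilic aromatic iodination goes to C5, the only free position of the trioxygenated ring and ortho to the free phenol, while the acyl-deactivated silyloxyphenyl ring is far less reactive.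

Step 13
Reactants: 20 (+)-limonene 1,2-oxide [(4R)-1-methyl-4-(prop-1-en-2-yl)-7-oxabicyclo[4.1.0]heptane; commercial cis/trans mixture]
Product: 22 (3R)-6-oxo-3-(prop-1-en-2-yl)heptanal, via diol 21 (not isolated)
Conditions: H5IO6 (1.2 equiv), THF/H2O, 0 °C → rt
Reagents that add atoms: water O
Why: Periodic acid hydrates the epoxide and cleaves the resulting 1,2-diol (Malaprade cleavage), so both epoxide diastereomers converge on one keto aldehyde while the isopropenyl group and the C4 stereocentre are untouched.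

Step 14
Reactants: 22 (3R)-6-oxo-3-(prop-1-en-2-yl)heptanal
Product: 23 (5R)-7,7-dimethoxy-5-(prop-1-en-2-yl)heptan-2-one
Conditions: HC(OMe)3 (1.5 equiv), MeOH, CeCl3·7H2O (cat.), rt
Reagents that add atoms: trimethyl orthoformate COC(OC)OC; methanol CO
Why: Lanthanide-catalysed acetalisation is selective for the aldehyde over the methyl ketone, which masks the aldehyde for the olefination.

Step 15
Reactants: 23 (5R)-7,7-dimethoxy-5-(prop-1-en-2-yl)heptan-2-one
Product: 24 (5R)-7,7-dimethoxy-2-methyl-5-(prop-1-en-2-yl)hept-1-ene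
Conditions: Ph3PCH3Br (1.5 equiv), KOtBu (1.4 equiv), THF, 0 °C → rt
Reagents that add atoms: methyltriphenylphosphonium bromide C[P+](c1ccccc1)(c1ccccc1)c1ccccc1.[Br-]
Why: Wittig methylenation of the methyl ketone installs the second 1,1-disubstituted alkene; the stereocentre is γ to the carbonyl and cannot epimerise.

Step 16
Reactants: 24 (5R)-7,7-dimethoxy-2-methyl-5-(prop-1-en-2-yl)hept-1-ene
Product: 25 (3R)-6-methyl-3-(prop-1-en-2-yl)hept-6-enal
Conditions: AcOH/THF/H2O (3:1:1), 40 °C
Reagents that add atoms: water O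
Why: Mild aqueous acid hydrolyses the dimethyl acetal without protonating the 1,1-disubstituted alkenes.

Step 17
Reactants: 25 (3R)-6-methyl-3-(prop-1-en-2-yl)hept-6-enal
Product: 28 (2S)-5-methyl-2-(prop-1-en-2-yl)hex-5-en-1-ol, via enamine 26 (not isolated), via nor-aldehyde 27 (not isolated)
Conditions: piperidine (1.2 equiv), 4 Å MS, toluene, rt; filter, evaporate; CuCl (10 mol %), O2 (1 atm), MeCN, 0 °C; filter through Celite; NaBH4, MeOH, −20 → 0 °C
Reagents that add atoms: dioxygen O=O
Why: Copper-catalysed oxygenation cleaves the electron-rich enamine C=C bond (Van Rheenen-type oxidative cleavage) and removes the aldehyde carbon as N-formylpiperidine while the isolated alkenes are inert to O2/Cu(I), and immediate borohydride reduction should keep the enolisable α-stereocentre of 27 from epimerising (the descriptor changes from R to S only through CIP priorities).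

Step 18
Reactants: 28 (2S)-5-methyl-2-(prop-1-en-2-yl)hex-5-en-1-ol
Product: 29 (3S)-3-(iodomethyl)-2,6-dimethylhepta-1,6-diene
Conditions: PPh3 (1.3 equiv), imidazole (1.5 equiv), I2 (1.3 equiv), CH2Cl2, 0 °C → rt
Reagents that add atoms: iodine II
Why: Appel-type iodination converts the primary alcohol by SN2 displacement of the alkoxyphosphonium ion without touching the adjacent stereocentre or the alkenes.

Step 19
Reactants: 19 (S)-{6-hydroxy-5-iodo-4-methoxy-2-[2-(triethylsilyloxy)propan-2-yl]-2,3-dihydrobenzofuran-7-yl}[3-(triisopropylsilyloxy)phenyl]methanone; 29 (3S)-3-(iodomethyl)-2,6-dimethylhepta-1,6-diene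
Product: 32 {(2S)-6-hydroxy-4-methoxy-5-[(2R)-5-methyl-2-(prop-1-en-2-yl)hex-5-en-1-yl]-2-[2-(triethylsilyloxy)propan-2-yl]-2,3-dihydrobenzofuran-7-yl}[3-(triisopropylsilyloxy)phenyl]methanone, via alkyllithium 30 (not isolated), via alkylzinc chloride 31 (not isolated)
Conditions: 29 (1.8 equiv), t-BuLi (3.6 equiv), Et2O/pentane, −78 °C; ZnCl2 (1.9 equiv, THF), −78 → 0 °C; then 19, Pd(OAc)2 (5 mol %), SPhos (10 mol %), THF, 25 → 40 °C, slow addition of 31
Reagents that add atoms: none
Why: Iodine–lithium exchange at −78 °C is non-radical and too cold for carbolithiation of the alkenes, transmetalation gives a primary alkylzinc whose stereocentre is β to the metal, and the Pd/SPhos Negishi coupling joins it to the doubly ortho-substituted aryl iodide while tolerating the ketone and the phenol, which is hydrogen-bonded to that ketone.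

Step 20
Reactants: 32 {(2S)-6-hydroxy-4-methoxy-5-[(2R)-5-methyl-2-(prop-1-en-2-yl)hex-5-en-1-yl]-2-[2-(triethylsilyloxy)propan-2-yl]-2,3-dihydrobenzofuran-7-yl}[3-(triisopropylsilyloxy)phenyl]methanone
Product: 33 {(2S)-6-hydroxy-2-(2-hydroxypropan-2-yl)-4-methoxy-5-[(2R)-5-methyl-2-(prop-1-en-2-yl)hex-5-en-1-yl]-2,3-dihydrobenzofuran-7-yl}(3-hydroxyphenyl)methanone (CNP0263422.2)
Conditions: TBAF (3 equiv), AcOH (3 equiv), THF, 0 °C → rt
Reagents that add atoms: none
Why: Buffered fluoride cleaves the aryl O–TIPS and tertiary O–TES bonds and leaves the phenolic ketone, both 1,1-disubstituted alkenes and both stereocentres untouched, so no acid meets the alkene-bearing phenol at the end.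

**Compound list**
1 | 2,4,6-trihydroxybenzaldehyde | O=Cc1c(O)cc(O)cc1O | starting material
2 | 2,6-dihydroxy-4-methoxybenzaldehyde | COc1cc(O)c(C=O)c(O)c1 | intermediate
3 | isobutylene oxide (2,2-dimethyloxirane) | CC1(C)CO1 | starting material
4 | 2-hydroxy-6-(2-hydroxy-2-methylpropoxy)-4-methoxybenzaldehyde | COc1cc(O)c(C=O)c(OCC(C)(C)O)c1 | intermediate
5 | 2-(tert-butyldimethylsilyloxy)-6-(2-hydroxy-2-methylpropoxy)-4-methoxybenzaldehyde | COc1cc(O[Si](C)(C)C(C)(C)C)c(C=O)c(OCC(C)(C)O)c1 | intermediate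
6 | 2-(tert-butyldimethylsilyloxy)-4-methoxy-6-[2-methyl-2-(triethylsilyloxy)propoxy]benzaldehyde | COc1cc(O[Si](C)(C)C(C)(C)C)c(C=O)c(OCC(C)(C)O[Si](CC)(CC)CC)c1 | intermediate
7 | p-toluenesulfonyl hydrazide | Cc1ccc(cc1)S(=O)(=O)NN | starting material
8 | (E)-N-tosylhydrazone of 6 (key-step precursor) | COc1cc(O[Si](C)(C)C(C)(C)C)c(/C=N/NS(=O)(=O)c2ccc(C)cc2)c(OCC(C)(C)O[Si](CC)(CC)CC)c1 | intermediate
9 | {2-(tert-butyldimethylsilyloxy)-4-methoxy-6-[2-methyl-2-(triethylsilyloxy)propoxy]phenyl}diazomethane | COc1cc(O[Si](C)(C)C(C)(C)C)c(C=[N+]=[N-])c(OCC(C)(C)O[Si](CC)(CC)CC)c1 | intermediate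
10 | (S)-4-(tert-butyldimethylsilyloxy)-6-methoxy-2-[2-(triethylsilyloxy)propan-2-yl]-2,3-dihydrobenzofuran (key-step product) | COc1cc2c(c(O[Si](C)(C)C(C)(C)C)c1)C[C@@H](C(C)(C)O[Si](CC)(CC)CC)O2 | intermediate
11 | methyl 3-hydroxybenzoate | COC(=O)c1cccc(O)c1 | starting material
12 | methyl 3-(triisopropylsilyloxy)benzoate | COC(=O)c1cccc(O[Si](C(C)C)(C(C)C)C(C)C)c1 | intermediate
13 | N-methoxy-N-methyl-3-(triisopropylsilyloxy)benzamide | CON(C)C(=O)c1cccc(O[Si](C(C)C)(C(C)C)C(C)C)c1 | intermediate
14 | 7-lithio derivative of 10 | COc1c([Li])c2c(c(O[Si](C)(C)C(C)(C)C)c1)C[C@@H](C(C)(C)O[Si](CC)(CC)CC)O2 | intermediate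
15 | (S)-{4-(tert-butyldimethylsilyloxy)-6-methoxy-2-[2-(triethylsilyloxy)propan-2-yl]-2,3-dihydrobenzofuran-7-yl}[3-(triisopropylsilyloxy)phenyl]methanone | COc1c(C(=O)c3cccc(O[Si](C(C)C)(C(C)C)C(C)C)c3)c2c(c(O[Si](C)(C)C(C)(C)C)c1)C[C@@H](C(C)(C)O[Si](CC)(CC)CC)O2 | intermediate
16 | (S)-{4-hydroxy-6-methoxy-2-[2-(triethylsilyloxy)propan-2-yl]-2,3-dihydrobenzofuran-7-yl}[3-(triisopropylsilyloxy)phenyl]methanone | COc1c(C(=O)c3cccc(O[Si](C(C)C)(C(C)C)C(C)C)c3)c2c(c(O)c1)C[C@@H](C(C)(C)O[Si](CC)(CC)CC)O2 | intermediate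
17 | (S)-{4,6-dimethoxy-2-[2-(triethylsilyloxy)propan-2-yl]-2,3-dihydrobenzofuran-7-yl}[3-(triisopropylsilyloxy)phenyl]methanone | COc1c(C(=O)c3cccc(O[Si](C(C)C)(C(C)C)C(C)C)c3)c2c(c(OC)c1)C[C@@H](C(C)(C)O[Si](CC)(CC)CC)O2 | intermediate
18 | (S)-{6-hydroxy-4-methoxy-2-[2-(triethylsilyloxy)propan-2-yl]-2,3-dihydrobenzofuran-7-yl}[3-(triisopropylsilyloxy)phenyl]methanone | Oc1c(C(=O)c3cccc(O[Si](C(C)C)(C(C)C)C(C)C)c3)c2c(c(OC)c1)C[C@@H](C(C)(C)O[Si](CC)(CC)CC)O2 | intermediate
19 | (S)-{6-hydroxy-5-iodo-4-methoxy-2-[2-(triethylsilyloxy)propan-2-yl]-2,3-dihydrobenzofuran-7-yl}[3-(triisopropylsilyloxy)phenyl]methanone | Oc1c(C(=O)c3cccc(O[Si](C(C)C)(C(C)C)C(C)C)c3)c2c(c(OC)c1I)C[C@@H](C(C)(C)O[Si](CC)(CC)CC)O2 | intermediate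
20 | (+)-limonene 1,2-oxide, (4R), cis/trans mixture | CC12OC1C[C@@H](CC2)C(=C)C | starting material
21 | (4R)-1-methyl-4-(prop-1-en-2-yl)cyclohexane-1,2-diol | CC1(O)C(O)C[C@@H](CC1)C(=C)C | intermediate
22 | (3R)-6-oxo-3-(prop-1-en-2-yl)heptanal | CC(=O)CC[C@H](CC=O)C(=C)C | intermediate
23 | (5R)-7,7-dimethoxy-5-(prop-1-en-2-yl)heptan-2-one | CC(=O)CC[C@H](CC(OC)OC)C(=C)C | intermediate
24 | (5R)-7,7-dimethoxy-2-methyl-5-(prop-1-en-2-yl)hept-1-ene | C=C(C)CC[C@H](CC(OC)OC)C(=C)C | intermediate
25 | (3R)-6-methyl-3-(prop-1-en-2-yl)hept-6-enal | C=C(C)CC[C@H](CC=O)C(=C)C | intermediate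
26 | 1-[(1E,3R)-6-methyl-3-(prop-1-en-2-yl)hepta-1,6-dien-1-yl]piperidine | C=C(C)CC[C@H](/C=C/N1CCCCC1)C(=C)C | intermediate
27 | (2S)-5-methyl-2-(prop-1-en-2-yl)hex-5-enal | C=C(C)CC[C@H](C=O)C(=C)C | intermediate
28 | (2S)-5-methyl-2-(prop-1-en-2-yl)hex-5-en-1-ol | C=C(C)CC[C@H](CO)C(=C)C | intermediate
29 | (3S)-3-(iodomethyl)-2,6-dimethylhepta-1,6-diene | C=C(C)CC[C@H](CI)C(=C)C | intermediate
30 | [(2S)-5-methyl-2-(prop-1-en-2-yl)hex-5-en-1-yl]lithium | C=C(C)CC[C@H](C[Li])C(=C)C | intermediate
31 | [(2S)-5-methyl-2-(prop-1-en-2-yl)hex-5-en-1-yl]zinc chloride | C=C(C)CC[C@H](C[Zn]Cl)C(=C)C | intermediate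
32 | {(2S)-6-hydroxy-4-methoxy-5-[(2R)-5-methyl-2-(prop-1-en-2-yl)hex-5-en-1-yl]-2-[2-(triethylsilyloxy)propan-2-yl]-2,3-dihydrobenzofuran-7-yl}[3-(triisopropylsilyloxy)phenyl]methanone | C=C(C)CC[C@H](Cc1c(O)c(C(=O)c2cccc(O[Si](C(C)C)(C(C)C)C(C)C)c2)c2c(c1OC)C[C@@H](C(C)(C)O[Si](CC)(CC)CC)O2)C(=C)C | intermediate
33 | {(2S)-6-hydroxy-2-(2-hydroxypropan-2-yl)-4-methoxy-5-[(2R)-5-methyl-2-(prop-1-en-2-yl)hex-5-en-1-yl]-2,3-dihydrobenzofuran-7-yl}(3-hydroxyphenyl)methanone | C=C(C)CC[C@H](Cc1c(O)c(C(=O)c2cccc(O)c2)c2c(c1OC)C[C@@H](C(C)(C)O)O2)C(=C)C | target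

**Step count**
Total: 20 steps. Longest linear sequence: 12 steps (1–6, 9–12, 19, 20). Side branches: steps 7–8 (aroyl partner) and steps 13–18 (side chain).

**Steps most likely to fail**

1. Step 6. The hydrogen-atom transfer from the hindered, non-benzylic OCH2 group may be too slow, so that carbene dimerisation (azine or stilbene formation) or simple reduction of the carbene radical takes over; facial discrimination in the ring closure may also be insufficient. The fallback sets out from 2 and comes back at 10, and it moves the stereo-defining event to a hydrogenation. Rap–Stoermer condensation of 2 with one equivalent of chloroacetone (K2CO3, DMF, 70 °C) would give 1-(4-hydroxy-6-methoxybenzofuran-2-yl)ethanone F1. Excess MeMgBr (THF, 0 °C) would give 2-(4-hydroxy-6-methoxybenzofuran-2-yl)propan-2-ol F2. TBSCl/imidazole would give the phenol silyl ether F3, and TESOTf/2,6-lutidine the bis-silyl benzofuran F4. Asymmetric hydrogenation of the furan C2=C3 bond of F4 with a Ru(II)–chiral NHC catalyst under H2 pressure, a known reaction of 2-substituted benzofurans, would then deliver 10.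

2. Step 19. The alkylzinc may be protonated by the phenol, oxidative addition and transmetalation may be slow at the iodide flanked by OMe and OH, and β-hydride elimination toward the conjugated diene may compete with reductive elimination. The fallback sets out from 19 and comes back at the target 33. The phenol is silylated (TBSOTf, 2,6-lutidine, CH2Cl2) to the 6-O-TBS aryl iodide F5. Alkyllithium 30, made as in step 19, is added to B-methoxy-9-BBN to form the lithium alkyl(methoxy)borinate F6. B-alkyl Suzuki–Miyaura coupling of F5 with F6 (Pd(dppf)Cl2, AsPh3, aq. K3PO4, DMF/THF, rt → 50 °C) would give the tris-silyl ether F7, and buffered TBAF would remove all three silyl groups to give 33.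

3. Step 17. The enamine may self-condense or be over-oxidised, and the α-stereocentre of the nor-aldehyde may epimerise (or the alkene move into conjugation) before reduction. The fallback sets out from 25 and comes back at 28, and it removes the carbon through a diol. Proline-catalysed α-aminoxylation of 25 with nitrosobenzene, followed by NaBH4 in the same flask, would give the 2-(anilinooxy) alcohol F8. N–O cleavage (cat. CuSO4, MeOH) would give the 1,2-diol F9. NaIO4 in THF/pH 7 buffer at 0 °C would cleave F9 to aldehyde 27 under neutral conditions, and 27 would be reduced at once with NaBH4 to 28.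

**Further compounds**
F1 | step 6 | 1-(4-hydroxy-6-methoxybenzofuran-2-yl)ethanone | COc1cc(O)c2cc(C(C)=O)oc2c1
F2 | step 6 | 2-(4-hydroxy-6-methoxybenzofuran-2-yl)propan-2-ol | COc1cc(O)c2cc(C(C)(C)O)oc2c1
F3 | step 6 | 2-[4-(tert-butyldimethylsilyloxy)-6-methoxybenzofuran-2-yl]propan-2-ol | COc1cc(O[Si](C)(C)C(C)(C)C)c2cc(C(C)(C)O)oc2c1
F4 | step 6 | 4-(tert-butyldimethylsilyloxy)-6-methoxy-2-[2-(triethylsilyloxy)propan-2-yl]benzofuran | COc1cc(O[Si](C)(C)C(C)(C)C)c2cc(C(C)(C)O[Si](CC)(CC)CC)oc2c1
F5 | step 19 | (S)-{6-(tert-butyldimethylsilyloxy)-5-iodo-4-methoxy-2-[2-(triethylsilyloxy)propan-2-yl]-2,3-dihydrobenzofuran-7-yl}[3-(triisopropylsilyloxy)phenyl]methanone | CC(C)(C)[Si](C)(C)Oc1c(C(=O)c3cccc(O[Si](C(C)C)(C(C)C)C(C)C)c3)c2c(c(OC)c1I)C[C@@H](C(C)(C)O[Si](CC)(CC)CC)O2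
F6 | step 19 | lithium 9-methoxy-9-[(2S)-5-methyl-2-(prop-1-en-2-yl)hex-5-en-1-yl]-9-boranuidabicyclo[3.3.1]nonane | [Li+].C=C(C)CC[C@H](C[B-]1(OC)C2CCCC1CCC2)C(=C)C
F7 | step 19 | {(2S)-6-(tert-butyldimethylsilyloxy)-4-methoxy-5-[(2R)-5-methyl-2-(prop-1-en-2-yl)hex-5-en-1-yl]-2-[2-(triethylsilyloxy)propan-2-yl]-2,3-dihydrobenzofuran-7-yl}[3-(triisopropylsilyloxy)phenyl]methanone | C=C(C)CC[C@H](Cc1c(O[Si](C)(C)C(C)(C)C)c(C(=O)c2cccc(O[Si](C(C)C)(C(C)C)C(C)C)c2)c2c(c1OC)C[C@@H](C(C)(C)O[Si](CC)(CC)CC)O2)C(=C)C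
F8 | step 17 | (3S)-6-methyl-2-[(phenylamino)oxy]-3-(prop-1-en-2-yl)hept-6-en-1-ol (C2 configuration immaterial) | C=C(C)CC[C@H](C(CO)ONc1ccccc1)C(=C)C
F9 | step 17 | (3S)-6-methyl-3-(prop-1-en-2-yl)hept-6-ene-1,2-diol (C2 configuration immaterial) | C=C(C)CC[C@H](C(O)CO)C(=C)C
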